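The synthesis cuts lactone ring D of the dihydroisocoumarin half on both sides of its C3–O2–C1 segment. That segment, with the methyl group on C3, is the skeleton of ethyl N,N-diisopropylcarbamate. The carbamate is nucleophilic at C3 after sparteine-mediated asymmetric deprotonation and electrophilic at C1. Its partner is a 2-bromobenzyl bromide. It is electrophilic at C4 and, after bromine–lithium exchange, nucleophilic at C8a; the two sites are 1,3-related through C4a of arene ring C. One flask thus forms C3–C4 and C1–C8a, closes ring D and sets (R)-C3. Demethylation follows, then a Friedel–Crafts union of C5, the only free carbon of ring C, with an o-quinone methide raised at C6′ of eugenin.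

Key step: step 5

Remark on the chemistry: unprimed locants C1–C8a follow isochroman-1-one numbering of the lactone half (arene ring C, lactone ring D). Primed locants follow chromone numbering (benzo ring A, pyranone ring B). The stereocentre C3 is read from the SMILES as (R). (–)-Sparteine and noreugenin are taken as catalogue compounds.

Step 1
Reactants: 1 3,5-dimethoxy-4-methylbenzoic acid
Product: 2 (3,5-dimethoxy-4-methylphenyl)methanol
Conditions: BH3·THF, THF, 0 °C to rt; then H2O
Reagents that add atoms: none
Why: Chemoselective borane reduction of the carboxylic acid through its acyloxyborane should leave the aryl methyl ethers untouched.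

Step 2
Reactants: 2 (3,5-dimethoxy-4-methylphenyl)methanol
Product: 3 (2-bromo-3,5-dimethoxy-4-methylphenyl)methanol
Conditions: NBS (1.0 equiv), MeCN, 0 °C
Reagents that add atoms: N-bromosuccinimide, O=C1CCC(=O)N1Br
Why: Electrophilic aromatic bromination, in which the two free ring positions are equivalent by symmetry and each lies ortho to one and para to the other methoxy group, so one equivalent should give a single monobromide that marks the future C8a.

Step 3
Reactants: 3 (2-bromo-3,5-dimethoxy-4-methylphenyl)methanol
Product: 4 2-bromo-1-(bromomethyl)-3,5-dimethoxy-4-methylbenzene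
Conditions: PBr3, CH2Cl2, 0 °C
Reagents that add atoms: phosphorus tribromide, BrP(Br)Br
Why: The primary benzylic alcohol is converted through its phosphite ester and SN2 displacement by bromide, which touches neither the aryl bromide nor the ethers.

Step 4
Reactants: 5 ethanol; 6 N,N-diisopropylcarbamoyl chloride
Product: 7 ethyl N,N-diisopropylcarbamate
Conditions: NaH, THF, 0 °C; then 6, reflux
Reagents that add atoms: none
Why: Nucleophilic acyl substitution (carbamoylation) of sodium ethoxide on the hindered carbamoyl chloride should give the base-resistant carbamate that carries C3, its methyl group, O2 and C1.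

Step 5
Reactants: 7 ethyl N,N-diisopropylcarbamate; 4 2-bromo-1-(bromomethyl)-3,5-dimethoxy-4-methylbenzene
Product: 12 (R)-6,8-dimethoxy-3,7-dimethylisochroman-1-one, via lithiated carbamate 8 (not isolated), via bromo carbamate 9 (not isolated), via aryllithium 10 (not isolated), via hydroxy amide 11 (not isolated)
Conditions: 7, s-BuLi, (–)-sparteine, Et2O, –78 °C; then 4, –78 °C; then t-BuLi (2 equiv), –78 °C to rt; then 6 M HCl, THF, reflux
Reagents that add atoms: none
Why: s-BuLi/(–)-sparteine removes the pro-S hydrogen of the OCH2 group of 7 to give the carbonyl-chelated, configurationally stable (S)-organolithium 8, which displaces the benzylic bromide of 4 with retention at the carbanion carbon and so forms C3–C4 and sets (R)-C3 in 9 under control of the chiral diamine. t-BuLi then exchanges the aryl bromine, and aryllithium 10 adds to the carbamate carbonyl through a six-membered ring (6-exo-trig, Parham cyclisation) to form C1–C8a. The tetrahedral adduct opens to the alkoxide of amide 11 (1,5 O-to-C carbamoyl shift of the anionic Fries type), and hot acid recloses ring D by 6-exo-trig attack of the C3 hydroxyl on the twisted, doubly ortho-substituted amide with loss of diisopropylamine, an acyl–oxygen process that leaves C3 untouched. The closest known reaction types are the asymmetric lithiation–substitution of O-alkyl carbamates, the Parham cyclisation of aryl bromides onto tethered carbamoyl groups and the lactonisation of ortho-(2-hydroxyalkyl)benzamides, here run in one flask as a formal [3+3] annulation. The step needs substitution at the benzylic C–Br before any exchange at the aryl C–Br, which the far higher SN2 reactivity of the benzylic site, the bulk and dipole stabilisation of 8 and the low temperature should secure. It also needs the aryl anion at C8a and not at C5 and no benzylic deprotonation with loss of the carbamate, which the bromine placed in step 2 and the speed of bromine–lithium exchange at –78 °C secure.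

Step 6
Reactants: 12 (R)-6,8-dimethoxy-3,7-dimethylisochroman-1-one
Product: 13 (R)-6,8-dihydroxy-3,7-dimethylisochroman-1-one
Conditions: BBr3 (excess), CH2Cl2, –78 °C to rt; then H2O
Reagents that add atoms: none
Why: Lewis-acid cleavage of aryl methyl ethers, in which the 8-OMe is activated by chelation to the lactone carbonyl and the 6-OMe is twisted out of conjugation by the 7-methyl group, should free both phenols without touching the secondary alkyl C3–O bond.

Step 7
Reactants: 14 noreugenin (5,7-dihydroxy-2-methyl-4H-chromen-4-one)
Product: 15 eugenin (5-hydroxy-7-methoxy-2-methyl-4H-chromen-4-one)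
Conditions: MeI (1.1 equiv), K2CO3, acetone, reflux
Reagents that add atoms: iodomethane, CI
Why: Williamson ether synthesis should be selective for the free and more acidic 7′-OH, because the 5′-OH is locked in a hydrogen bond to the C4′ carbonyl.

Step 8
Reactants: 15 eugenin
Product: 16 cyclic phenylboronate of 6-(hydroxymethyl)eugenin (six-membered O5′–B(Ph)–O–CH2–C6′ ring fused to ring A)
Conditions: PhB(OH)2, (CH2O)n, EtCO2H (cat.), toluene, reflux, Dean–Stark
Reagents that add atoms: phenylboronic acid, OB(O)c1ccccc1; paraformaldehyde (formaldehyde unit), C=O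
Why: In this boronic-acid-templated ortho-hydroxymethylation of a phenol, the aryl boronate formed at O5′ binds formaldehyde and delivers it through a six-membered transition state to the only free ortho carbon C6′, so the para carbon C8′ cannot compete and the product is held as the stable benzodioxaborin.

Step 9
Reactants: 16 cyclic phenylboronate of 6-(hydroxymethyl)eugenin; 13 (R)-6,8-dihydroxy-3,7-dimethylisochroman-1-one
Product: 18 CNP0180307.1, via o-quinone methide 17 (not isolated)
Conditions: 13 (1.5 equiv), TsOH·H2O (cat.), 1,4-dioxane, 80 °C, slow addition of 16; aqueous work-up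
Reagents that add atoms: none
Why: Acid-induced opening of the benzodioxaborin should release o-quinone methide 17, which alkylates 13 in a Friedel–Crafts reaction at C5, the only unsubstituted carbon of ring C and ortho and para to its two hydroxyl groups, while O-alkylation stays reversible.

Compound list
1 | 3,5-dimethoxy-4-methylbenzoic acid | COc1cc(C(=O)O)cc(OC)c1C | starting material
2 | (3,5-dimethoxy-4-methylphenyl)methanol | COc1cc(CO)cc(OC)c1C | intermediate
3 | (2-bromo-3,5-dimethoxy-4-methylphenyl)methanol | COc1cc(CO)c(Br)c(OC)c1C | intermediate
4 | 2-bromo-1-(bromomethyl)-3,5-dimethoxy-4-methylbenzene | COc1cc(CBr)c(Br)c(OC)c1C | intermediate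
5 | ethanol | CCO | starting material
6 | N,N-diisopropylcarbamoyl chloride | CC(C)N(C(C)C)C(=O)Cl | starting material
7 | ethyl N,N-diisopropylcarbamate | CCOC(=O)N(C(C)C)C(C)C | intermediate
8 | (S)-1-lithioethyl N,N-diisopropylcarbamate (as its (–)-sparteine complex) | C[C@H]([Li])OC(=O)N(C(C)C)C(C)C | intermediate
9 | (R)-1-(2-bromo-3,5-dimethoxy-4-methylphenyl)propan-2-yl N,N-diisopropylcarbamate | C[C@H](Cc1cc(OC)c(C)c(OC)c1Br)OC(=O)N(C(C)C)C(C)C | intermediate
10 | (R)-1-(2-lithio-3,5-dimethoxy-4-methylphenyl)propan-2-yl N,N-diisopropylcarbamate | C[C@H](Cc1cc(OC)c(C)c(OC)c1[Li])OC(=O)N(C(C)C)C(C)C | intermediate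
11 | 2-[(2R)-2-hydroxypropyl]-4,6-dimethoxy-5-methyl-N,N-diisopropylbenzamide | C[C@@H](O)Cc1cc(OC)c(C)c(OC)c1C(=O)N(C(C)C)C(C)C | intermediate
12 | (R)-6,8-dimethoxy-3,7-dimethylisochroman-1-one | COc1cc2C[C@@H](C)OC(=O)c2c(OC)c1C | intermediate
13 | (R)-6,8-dihydroxy-3,7-dimethylisochroman-1-one | Cc1c(O)cc2C[C@@H](C)OC(=O)c2c1O | intermediate
14 | noreugenin (5,7-dihydroxy-2-methyl-4H-chromen-4-one) | Cc1cc(=O)c2c(O)cc(O)cc2o1 | starting material
15 | eugenin (5-hydroxy-7-methoxy-2-methyl-4H-chromen-4-one) | COc1cc(O)c2c(c1)oc(C)cc2=O | intermediate
16 | cyclic phenylboronate of 6-(hydroxymethyl)eugenin | COc1cc2oc(C)cc(=O)c2c3OB(c4ccccc4)OCc13 | intermediate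
17 | o-quinone methide of eugenin (C5′=O, C6′=CH2) | C=C1C(OC)=CC2=C(C1=O)C(=O)C=C(C)O2 | intermediate
18 | (3R)-6,8-dihydroxy-5-[(5-hydroxy-7-methoxy-2-methyl-4-oxo-4H-chromen-6-yl)methyl]-3,7-dimethylisochroman-1-one (CNP0180307.1) | COc1cc2oc(C)cc(=O)c2c(O)c1Cc1c(O)c(C)c(O)c2c1C[C@@H](C)OC2=O | target

Total step count: 9. Longest linear sequence: 6 steps (1, 2, 3, 5, 6, 9).

Steps most likely to fail

Step 5. Electron transfer or bromine–lithium exchange between 8 and 4 may take the place of clean substitution. That would erode the configuration at C3 and homocouple the benzyl unit. The carbamoyl transfer at the hindered carbonyl may also be too slow. The fallback sets out from 4 and 7 and comes back at 12. It makes C3–C4 by lithiation–borylation instead of alkylation and brings in C1 as carbon monoxide.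
- Copper-catalysed borylation of the benzylic bromide of 4 (B2pin2, CuI, PPh3, LiOMe, DMF, rt) should give the benzylic pinacol boronate F1 with the aryl bromide intact.
- Addition of F1 at –78 °C to 8, made from 7 as in step 5, gives the lithium boronate complex F2.
- Its stereospecific 1,2-metalate rearrangement on warming expels the carbamate with inversion and gives the (R)-secondary boronic ester F3.
- Oxidation with NaOH/H2O2, with retention, gives the (R)-bromo alcohol F4.
- Carbonylative lactonisation of its aryl bromide (CO, Pd(OAc)2, Xantphos, Et3N, toluene, 100 °C) gives 12.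

Step 8. The hydrogen bond and boron chelation between O5′ and the C4′ carbonyl may deactivate ring A so far that formaldehyde transfer stalls. The fallback sets out from 15 and comes back at 17. It replaces the templated C–H functionalisation by halogenation and cross-coupling.
- Ortho-selective iodination with benzyltrimethylammonium dichloroiodate and CaCO3 in CH2Cl2–MeOH should give 6-iodoeugenin F5.
- Stille coupling with (tributylstannyl)methanol (Pd(PPh3)4, 1,4-dioxane, 100 °C) gives 6-(hydroxymethyl)eugenin F6.
- F6 loses water under the conditions of step 9 to give 17 and so returns to the route.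

Step 9. Self-condensation of the quinone methide at C8′ of a second chromone unit, and over-alkylation of the product, may outrun the cross-coupling. The fallback sets out from 15 and 13 and comes back at 18. It moves the electrophile to the aldehyde level, where no quinone methide exists before the two halves are joined.
- Ortho-formylation of the magnesium phenoxide of 15 (MgCl2, Et3N, paraformaldehyde, MeCN, reflux) should give 6-formyleugenin F7.
- In CF3CO2H/CH2Cl2 with Et3SiH, C5 of 13 adds to the protonated aldehyde to give the diaryl carbinol F8.
- Ionisation of F8 and hydride capture (reductive Friedel–Crafts alkylation, ionic hydrogenation) give 18.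

Further compounds
F1 | step 5 | 2-(2-bromo-3,5-dimethoxy-4-methylbenzyl)-4,4,5,5-tetramethyl-1,3,2-dioxaborolane | COc1cc(CB2OC(C)(C)C(C)(C)O2)c(Br)c(OC)c1C
F2 | step 5 | lithium boronate complex from 8 and F1 | C[C@H]([B-]1(Cc2cc(OC)c(C)c(OC)c2Br)OC(C)(C)C(C)(C)O1)OC(=O)N(C(C)C)C(C)C.[Li+]
F3 | step 5 | (R)-2-[1-(2-bromo-3,5-dimethoxy-4-methylphenyl)propan-2-yl]-4,4,5,5-tetramethyl-1,3,2-dioxaborolane | C[C@@H](B1OC(C)(C)C(C)(C)O1)Cc1cc(OC)c(C)c(OC)c1Br
F4 | step 5 | (R)-1-(2-bromo-3,5-dimethoxy-4-methylphenyl)propan-2-ol | C[C@@H](O)Cc1cc(OC)c(C)c(OC)c1Br
F5 | step 8 | 6-iodoeugenin | COc1cc2oc(C)cc(=O)c2c(O)c1I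
F6 | step 8 | 6-(hydroxymethyl)eugenin | COc1cc2oc(C)cc(=O)c2c(O)c1CO
F7 | step 9 | 6-formyleugenin | COc1cc2oc(C)cc(=O)c2c(O)c1C=O
F8 | step 9 | diaryl carbinol from F7 and 13 (both carbinol epimers) | COc1cc2oc(C)cc(=O)c2c(O)c1C(O)c1c(O)c(C)c(O)c2c1C[C@@H](C)OC2=O
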